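For 6 questions on 3 flasks we reckon one number per flask: the free monomer left at the end.

the same everywhere: free monomer 0.12 M; initiator 0.21 mol%
- zeta: protic impurity 0.036 M; temperature 25 °C; run made earlier
- east: protic impurity 0.0240 M; temperature 25 °C; time 12 d
- north-west: protic impurity 0.0240 M; temperature 40 °C; time 12 d
- south-west: protic impurity 0.0240 M; temperature 55 °C; time 12 d

- zeta (time / h: free monomer / %, monomer in chains / %, over-reaction product / %): 6.00: 57.5, 22.2, 4.7; 12.0: 40.5, 23.1, 13.3; 15.0: 34.8, 23.9, 16.9; 25.0: 26.3, 18.5, 29.0; 30.0: 22.7, 16.5, 35.5

(scatter of a reading: 1 percentage point)

- the numbers in the tables scatter by 1 percentage point (one standard deviation)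
- steps under discussion: free monomer + initiating radical -> growing radical + monomer in chains; initiator -> 2 initiating radical; 2 growing radical -> dead chain; monomer in chains -> over-reaction product; free monomer + growing radical -> monomer in chains + growing radical; protic impurity + free monomer -> quenched substrate
- the earlier runs do not show what temperature does; that part of a forecast is a guess
- no earlier run changes the charge of protic impurity; that part of a forecast is a guess

- which of these there is most of at the end, counted by the free monomer in it, east (monomer in chains / over-reaction product / free monomer)
- which of these there is most of at the end, counted by the free monomer in it, north-west (monomer in chains / over-reaction product / free monomer)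
- which of these there is most of at the end, counted by the free monomer in it, south-west (monomer in chains / over-reaction product / free monomer)
- amount of the one of these that there is most of at the end, in percent of the free monomer charged, east
- amount of the one of these that there is most of at the end, in percent of the free monomer charged, north-west
- amount of the one of these that there is most of at the end, in percent of the free monomer charged, south-west

1. The concentration that sets the order is that of the growing radical, [L]. It is made from initiator and lost in pairs, so at steady state it goes as the square root of the initiator and holds no free monomer term. Chain growth therefore takes free monomer M pseudo-first-order, with k = k_p[L], where k_p is the propagation constant. We call the reach Λ the integral of k over time, so that chain growth cuts M by the factor exp(−Λ).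

2. In the zeta run the balance is short by 25.3% at the last reading, against an impurity charge of 30.0%. We take the quench as one to one, which leaves east 80.0% of its free monomer for chains.

3. In the zeta run, product growth over mean monomer in chains gives a reading of 0.0663 h⁻¹, so the time of east is far longer than the lifetime of monomer in chains read here. At the end of east we count monomer in chains as over-reaction product.

4. Monomer entering chains, divided by mean free monomer, summed interval by interval, gives the zeta reach: 0.652 up to 15.0 h, then 0.403 up to 30.0 h. Initiator decays first-order, so equal windows shrink by one factor, and the series sums to 1.71.

5. That factor is the weak link, since it rests on few readings with their scatter. Cutting at 12.0 h instead gives 0.535, then 0.336 up to 25.0 h. Per hour, that sums to 1.27. We commit to the mean, 1.49, the reach at long times, the total the initiator can still drive.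

6. By our reckoning east then keeps 18.0% free monomer and makes 62.0% over-reaction product. The earlier runs do not show what temperature does, so our own reckoning stops at east.

The forecast says over-reaction product at 64% in east, over-reaction product at 48% in north-west and free monomer at 47% in south-west, holding that warming “burns initiator much faster”. Its east lies above our figure.

The flasks give over-reaction product at 61.5% in east, over-reaction product at 55.7% in north-west and over-reaction product at 50.1% in south-west.

    free monomer + initiating radical → growing radical + monomer in chains (k = 90000 M⁻¹ s⁻¹, Ea = 14.0 kJ mol⁻¹)
    initiator → 2 initiating radical (k = 0.00160 min⁻¹, Ea = 90.0 kJ mol⁻¹)
    2 growing radical → dead chain (k = 5.30 × 10⁷ M⁻¹ s⁻¹, Ea = 11.0 kJ mol⁻¹)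
    monomer in chains → over-reaction product (k = 0.00100 min⁻¹, Ea = 105 kJ mol⁻¹)
    free monomer + growing radical → monomer in chains + growing radical, rate k5*[growing radical]*[free monomer] (k = 94000 M⁻¹ min⁻¹, Ea = 39.0 kJ mol⁻¹)
    protic impurity + free monomer → quenched substrate (k = 0.0280 M⁻¹ min⁻¹, Ea = 75.0 kJ mol⁻¹)
    (constants at 25 °C)

South-west stops with 29.9% free monomer, since removing the reaction of 2 growing radical to dead chain lifts its over-reaction product from 50.1% to 99.6%. Read back through our factor exp(−Λ), that end is a reach of 0.984, against the forecast's 0.5, which is where the two part. That reach for south-west is 0.661 of our 1.49.

A neighbour flask is south-west with 0.052 mol% initiator, so the square root gives a reach of 0.490 and 49.0% free monomer. The computed flask holds 49.8%.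

All runs come from a simulation for an exercise; scatter was added.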